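## Retrosynthetic overview

1. The C8 ester is made last, from the free C8 alcohol and (S)-2-methylbutanoic anhydride.
2. Key disconnection C7–C8: the ten-membered ring is closed by chromium-mediated addition of the β-carbon of a 3-(bromomethyl)butenolide (a lactone homoenolate equivalent) to the C8 aldehyde. This one step also creates the exocyclic methylene and the C7 and C8 stereocentres.
3. The C1=C10 enal comes from cross-metathesis of a terminal alkene with 4,4-dimethoxy-2-methylidenebutanal.
4. The butenolide and C6 come from an asymmetric Ni/Cr coupling of a (Z)-β-iodoacrylate with an (E)-enal. Ring order: butenolide first, ten-membered carbocycle second.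
5. The ring-cis C4=C5 alkene with its CH2OAc group comes from copper-catalysed anti-carbomagnesiation of but-2-yne-1,4-diol.

Assumption: atom labels C1–C15 follow germacrane numbering (C12 lactone carbonyl, C13 exocyclic methylene, C14 aldehyde, C15 CH2OAc); the (S)-configured Kishi-type ligand is taken to give the 5R butenolide, and its enantiomer is used if the facial sense is the reverse.

## Route

Step 1
Reactants: 1 but-2-yne-1,4-diol; 2 but-3-en-1-ylmagnesium bromide
Product: 4 (2E)-2-(but-3-en-1-yl)but-2-ene-1,4-diol, via alkenylmagnesium chelate 3 (not isolated)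
Conditions: 2 (3.5 equiv), CuI (10 mol%), THF, 0 °C to reflux; then H2O
Reagents that add atoms: none
Why: Copper-catalysed alkoxide-directed anti-carbomagnesiation of the symmetric alkyne puts the butenyl group (C1–C3) on C4 and magnesium on C5, held cis to the C15 alkoxide in a five-membered chelate, so protonation leaves C3 cis to C6 and C15 trans to C6, the ring-cis C4=C5 geometry of the target.

Step 2
Reactants: 4
Product: 5 (2E)-3-(hydroxymethyl)hepta-2,6-dienal
Conditions: activated MnO2 (10 equiv), CH2Cl2, 20 °C
Reagents that add atoms: none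
Why: Allylic oxidation with MnO2 should favour the C6 carbinol, a less hindered 3,3-disubstituted (neryl-type) allylic alcohol, over the C15 carbinol on the fully substituted alkene carbon; the enal formed deactivates the second alcohol, the geometry is kept as in nerol to neral, and the trans CH2OH cannot lactolise.

Step 3
Reactants: 5
Product: 6 (2E)-3-(acetoxymethyl)hepta-2,6-dienal
Conditions: Ac2O, pyridine, DMAP (cat.), CH2Cl2, 0 °C
Reagents that add atoms: acetic anhydride CC(=O)OC(C)=O
Why: DMAP-catalysed acetylation of the only remaining alcohol installs the C15 acetate of the target at low temperature without touching the enal geometry.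

Step 4
Reactants: 7 methyl propiolate
Product: 9 methyl (2Z)-2-(hydroxymethyl)-3-iodoprop-2-enoate, via magnesium iodoallenolate 8 (not isolated)
Conditions: MgI2 (1.2 equiv), paraformaldehyde, CH2Cl2, 0 °C to 20 °C; then H2O
Reagents that add atoms: magnesium iodide [Mg+2].[I-].[I-]; formaldehyde C=O
Why: β-Iodo Baylis–Hillman (iodo-aldol) reaction: iodide adds to the ynoate, and allenolate 8 is hydroxymethylated at the α-carbon anti to iodine, which places iodine cis to the ester.

Step 5
Reactants: 6; 9
Product: 12 (5R)-5-[(1E)-2-(acetoxymethyl)hexa-1,5-dien-1-yl]-3-(hydroxymethyl)furan-2(5H)-one, via alkenylchromium dichloride 10 (not isolated), via hydroxy ester 11 (not isolated)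
Conditions: CrCl2 (4 equiv), Kishi-type (S)-oxazoline–sulfonamide ligand (4.4 equiv), Et3N, NiCl2 (2 mol%), THF, 20 °C; then H2O
Reagents that add atoms: none
Why: Asymmetric Nozaki–Hiyama–Kishi alkenylation: zerovalent nickel inserts into the C–I bond, transmetalation gives alkenylchromium 10 with retention of geometry, ligand-controlled addition to one aldehyde face sets C6 as R, and alkoxide 11, cis to the ester, lactonises to the butenolide.

Step 6
Reactants: 12
Product: 13 (5R)-5-[(1E)-2-(acetoxymethyl)hexa-1,5-dien-1-yl]-3-(bromomethyl)furan-2(5H)-one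
Conditions: CBr4 (1.1 equiv), PPh3 (1.05 equiv), CH2Cl2, 0 °C
Reagents that add atoms: carbon tetrabromide BrC(Br)(Br)Br
Why: Appel bromination of the primary allylic alcohol under neutral conditions, done before any aldehyde is present; the conjugated primary bromide is the stable allylic isomer and C6 is untouched.

Step 7
Reactants: 14 4,4-dimethoxybutanenitrile
Product: 16 4,4-dimethoxybutanal, via N-alumino imine 15 (not isolated)
Conditions: iBu2AlH (1.1 equiv), CH2Cl2, −78 °C; then H2O, SiO2, 0 °C
Reagents that add atoms: water O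
Why: Partial reduction of the nitrile by iBu2AlH stops at the aluminium imine 15, which hydrolyses to the aldehyde on mild work-up with the acetal intact.

Step 8
Reactants: 16
Product: 17 4,4-dimethoxy-2-methylidenebutanal
Conditions: 37% aq. CH2O, pyrrolidine (10 mol%), propionic acid (10 mol%), i-PrOH, 45 °C
Reagents that add atoms: formaldehyde C=O
Why: Organocatalytic α-methylenation (Mannich condensation then amine elimination) gives the 2-substituted acrolein under nearly neutral conditions that spare the acetal.

Step 9
Reactants: 13; 17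
Product: 18 (5R)-5-[(1E,5E)-2-(acetoxymethyl)-6-formyl-8,8-dimethoxyocta-1,5-dien-1-yl]-3-(bromomethyl)furan-2(5H)-one
Conditions: second-generation Hoveyda–Grubbs catalyst (5 mol%), 17 (3 equiv), CH2Cl2, 40 °C
Reagents that add atoms: none
Why: Olefin cross-metathesis of the only terminal alkene with the non-dimerising 2-substituted acrolein gives the trisubstituted enal as its favoured isomer (C14 trans to C2, as in methacrolein cross-metathesis); the other alkenes are trisubstituted or electron-poor and inert, and the phosphine-free catalyst tolerates the allylic bromide.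

Step 10
Reactants: 18
Product: 19 (5R)-5-[(1E,5E)-2-(acetoxymethyl)-6-formyl-8-oxoocta-1,5-dien-1-yl]-3-(bromomethyl)furan-2(5H)-one
Conditions: 5% aq. oxalic acid, THF, 20 °C; used at once
Reagents that add atoms: water O
Why: Mild acid-catalysed acetal hydrolysis frees the C8 aldehyde without harming the allylic bromide, acetate or butenolide and without moving the C1=C10 alkene out of conjugation.

Step 11
Reactants: 19
Product: 21 (1(10)E,4E,6R,7R,8S)-15-acetoxy-8-hydroxy-14-oxogermacra-1(10),4,11(13)-trien-12,6-olide, via allylchromium dichloride 20 (not isolated)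
Conditions: CrCl2 (10 equiv), THF, 2 mM, slow addition of 19 over 10 h, 20 °C; then H2O
Reagents that add atoms: none
Why: Proposed new method: divalent chromium inserts into the allylic C–Br bond to give allylchromium 20, in which the lactone β-carbon C7 (normally an acceptor site) is nucleophilic and adds to the C8 aldehyde through a six-membered chair transition state (intramolecular Nozaki–Hiyama allylation; closest known cases are the intermolecular chromium-mediated additions of 3-(bromomethyl)furan-2(5H)-one to aldehydes and Barbier macrocyclisations of 2-(bromomethyl)acrylates to germacranolides); C8 bonds to C7 on the face opposite the C6 side chain (trans lactone, 7R), the ring-locked alkene geometry (C6 trans to the CH2Cr carbon) gives the anti adduct (8S), the double bond shifts to C11=C13, and the conjugated α-branched C14 aldehyde is the slower electrophile and would need a nine-membered ring.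

Step 12
Reactants: 21; 22 (S)-2-methylbutanoic anhydride
Product: 23 (1(10)E,4E,6R,7R,8S)-15-acetoxy-8-[(2S)-2-methylbutanoyloxy]-14-oxogermacra-1(10),4,11(13)-trien-12,6-olide (CNP0230988.8)
Conditions: 22 (1.5 equiv), DMAP (cat.), pyridine, CH2Cl2, 0 °C
Reagents that add atoms: none
Why: DMAP-catalysed acylation of the secondary C8 alcohol with the preformed anhydride keeps the (S) α-centre of the acyl group; no ring stereocentre is touched, and chromatography removes the diastereomer that any minor enantiomer from step 5 would give.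

## Compound list

1 | but-2-yne-1,4-diol | OCC#CCO | starting material
2 | but-3-en-1-ylmagnesium bromide | C=CCC[Mg]Br | starting material
3 | alkenylmagnesium chelate (C5–Mg–O15 five-membered ring, C6–OMgBr) | C=CCCC1=C(CO[Mg]Br)[Mg]OC1 | intermediate
4 | (2E)-2-(but-3-en-1-yl)but-2-ene-1,4-diol | OC/C=C(/CO)CCC=C | intermediate
5 | (2E)-3-(hydroxymethyl)hepta-2,6-dienal | O=C/C=C(/CO)CCC=C | intermediate
6 | (2E)-3-(acetoxymethyl)hepta-2,6-dienal | O=C/C=C(/COC(C)=O)CCC=C | intermediate
7 | methyl propiolate | C#CC(=O)OC | starting material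
8 | magnesium iodoallenolate | IC=C=C(OC)O[Mg]I | intermediate
9 | methyl (2Z)-2-(hydroxymethyl)-3-iodoprop-2-enoate | I/C=C(/CO)C(=O)OC | intermediate
10 | alkenylchromium dichloride (chiral ligand not drawn) | Cl[Cr](Cl)/C=C(/CO)C(=O)OC | intermediate
11 | methyl (2Z,4R,5E)-6-(acetoxymethyl)-4-hydroxy-2-(hydroxymethyl)deca-2,5,9-trienoate (present as its chromium alkoxide) | OC/C(C(=O)OC)=C/[C@@H](/C=C(/COC(C)=O)CCC=C)O | intermediate
12 | (5R)-5-[(1E)-2-(acetoxymethyl)hexa-1,5-dien-1-yl]-3-(hydroxymethyl)furan-2(5H)-one | OCC1=C[C@@H](/C=C(/COC(C)=O)CCC=C)OC1=O | intermediate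
13 | (5R)-5-[(1E)-2-(acetoxymethyl)hexa-1,5-dien-1-yl]-3-(bromomethyl)furan-2(5H)-one | BrCC1=C[C@@H](/C=C(/COC(C)=O)CCC=C)OC1=O | intermediate
14 | 4,4-dimethoxybutanenitrile | N#CCCC(OC)OC | starting material
15 | N-(diisobutylalumanyl) imine of 4,4-dimethoxybutanal | COC(OC)CCC=N[Al](CC(C)C)CC(C)C | intermediate
16 | 4,4-dimethoxybutanal | O=CCCC(OC)OC | intermediate
17 | 4,4-dimethoxy-2-methylidenebutanal | C=C(C=O)CC(OC)OC | intermediate
18 | (5R)-5-[(1E,5E)-2-(acetoxymethyl)-6-formyl-8,8-dimethoxyocta-1,5-dien-1-yl]-3-(bromomethyl)furan-2(5H)-one | BrCC1=C[C@@H](/C=C(/COC(C)=O)CC/C=C(/C=O)CC(OC)OC)OC1=O | intermediate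
19 | (5R)-5-[(1E,5E)-2-(acetoxymethyl)-6-formyl-8-oxoocta-1,5-dien-1-yl]-3-(bromomethyl)furan-2(5H)-one | BrCC1=C[C@@H](/C=C(/COC(C)=O)CC/C=C(/C=O)CC=O)OC1=O | intermediate
20 | allylchromium dichloride of 19 (CrCl2 on C13, solvent ligands not drawn) | Cl[Cr](Cl)CC1=C[C@@H](/C=C(/COC(C)=O)CC/C=C(/C=O)CC=O)OC1=O | intermediate
21 | (1(10)E,4E,6R,7R,8S)-15-acetoxy-8-hydroxy-14-oxogermacra-1(10),4,11(13)-trien-12,6-olide (both ring alkenes cis within the ring, trans-fused lactone) | C=C1C(=O)O[C@@H]2/C=C(/COC(C)=O)CC/C=C(/C=O)C[C@H](O)[C@@H]12 | intermediate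
22 | (S)-2-methylbutanoic anhydride | CC[C@H](C)C(=O)OC(=O)[C@@H](C)CC | starting material
23 | CNP0230988.8, the 8-O-[(2S)-2-methylbutanoyl] ester of 21 | C=C1C(=O)O[C@@H]2/C=C(/COC(C)=O)CC/C=C(/C=O)C[C@H](OC(=O)[C@@H](C)CC)[C@@H]12 | target

## Step count and risks

Total step count: 12. Longest linear sequence: 9 steps (1, 2, 3, 5, 6, 9, 10, 11, 12). The route is a paper design; nothing in it has been run.

Steps most likely to fail:

**Step 11 (ring closure).** The risks are attack at the C14 aldehyde, a wrong ring fusion, and lactol formation between the new C8 alcohol and the C14 aldehyde before step 12. The fallback sets out from 18 and returns at 23, and keeps C14 at the alcohol level until the end. Reduction of the enal with NaBH4 and CeCl3·7H2O in MeOH at −78 °C gives allylic alcohol F5. Oxalic acid hydrolysis of the acetal gives hydroxy aldehyde F6, which sits as a lactol and now holds a single aldehyde. The same CrCl2 ring closure gives macrocyclic diol F7. TBSCl and imidazole silylate the primary allylic alcohol to give silyl ether F8. Acylation with 22 gives ester F9. HF·pyridine gives allylic alcohol F10. MnO2 then oxidises C14 to give 23.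

**Step 5 (asymmetric Ni/Cr coupling).** The enantioselectivity with this iodoacrylate and a β,β-disubstituted enal is not known. The fallback sets out from 6 and returns at 12. Addition of methyl propiolate 7 to the aldehyde with Me2Zn and the ProPhenol ligand gives ynoate F3. Semihydrogenation over Pd/CaCO3 poisoned by Pb(OAc)2 and quinoline gives the (Z)-enoate, which lactonises to butenolide F4. Morita–Baylis–Hillman hydroxymethylation with aqueous formaldehyde and imidazole gives 12.

**Step 2 (selective oxidation).** The two primary allylic alcohols may not be told apart well enough. The fallback sets out from 4 and returns at 6. Acetylation of both alcohols gives diacetate F1. Candida antarctica lipase B in pH 7 buffer removes the less hindered C6 acetate to give monoacetate F2. MnO2 then gives 6.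

## Further compounds

F1 | step 2 | (2E)-2-(but-3-en-1-yl)but-2-ene-1,4-diyl diacetate | CC(=O)OC/C=C(/COC(C)=O)CCC=C
F2 | step 2 | (2E)-2-(but-3-en-1-yl)-4-hydroxybut-2-en-1-yl acetate | OC/C=C(/COC(C)=O)CCC=C
F3 | step 5 | methyl (4R,5E)-6-(acetoxymethyl)-4-hydroxydeca-5,9-dien-2-ynoate | COC(=O)C#C[C@H](O)/C=C(/COC(C)=O)CCC=C
F4 | step 5 | (5S)-5-[(1E)-2-(acetoxymethyl)hexa-1,5-dien-1-yl]furan-2(5H)-one (same spatial arrangement at C6 as 12) | O=C1C=C[C@@H](/C=C(/COC(C)=O)CCC=C)O1
F5 | step 11 | (5R)-5-[(1E,5E)-2-(acetoxymethyl)-6-(hydroxymethyl)-8,8-dimethoxyocta-1,5-dien-1-yl]-3-(bromomethyl)furan-2(5H)-one | BrCC1=C[C@@H](/C=C(/COC(C)=O)CC/C=C(/CO)CC(OC)OC)OC1=O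
F6 | step 11 | (5R)-5-[(1E,5E)-2-(acetoxymethyl)-6-(hydroxymethyl)-8-oxoocta-1,5-dien-1-yl]-3-(bromomethyl)furan-2(5H)-one (open form of the lactol) | BrCC1=C[C@@H](/C=C(/COC(C)=O)CC/C=C(/CO)CC=O)OC1=O
F7 | step 11 | 14-hydroxy analogue of 21 (macrocyclic 8,14-diol) | C=C1C(=O)O[C@@H]2/C=C(/COC(C)=O)CC/C=C(/CO)C[C@H](O)[C@@H]12
F8 | step 11 | 14-O-tert-butyldimethylsilyl ether of F7 | C=C1C(=O)O[C@@H]2/C=C(/COC(C)=O)CC/C=C(/CO[Si](C)(C)C(C)(C)C)C[C@H](O)[C@@H]12
F9 | step 11 | 8-O-[(2S)-2-methylbutanoyl] ester of F8 | C=C1C(=O)O[C@@H]2/C=C(/COC(C)=O)CC/C=C(/CO[Si](C)(C)C(C)(C)C)C[C@H](OC(=O)[C@@H](C)CC)[C@@H]12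
F10 | step 11 | 14-hydroxy analogue of 23 | C=C1C(=O)O[C@@H]2/C=C(/COC(C)=O)CC/C=C(/CO)C[C@H](OC(=O)[C@@H](C)CC)[C@@H]12
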